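The data come from a simulation from invented constants, and the scatter is random.

You asked for a quick number and your hunch was that the free base matters, so we start from the late readings. At 90.0 s the summer run has 18.8% of its electrophile left; at 80.0 s the dawn run, with twice the free base, has 22.7%.

common to all: electrophile 20 mM
- summer: nucleophile 60 mM; free base 30 mM; the very flask that is asked about, followed so far
- dawn: nucleophile 60 mM; free base 60 mM; run made earlier
- flask: nucleophile 60.0 mM; free base 30.0 mM; time 3.0 min

| run | time / s | electrophile / % | target / % |
|---|---|---|---|
| summer | 10.0 | 79.8 | 21.4 |
| summer | 20.0 | 64.1 | 35.9 |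
| summer | 30.0 | 52.2 | 48.1 |
| summer | 50.0 | 35.8 | 62.0 |
| summer | 60.0 | 30.8 | 68.4 |
| summer | 90.0 | 18.8 | 79.7 |
| dawn | 10.0 | 78.4 | 21.3 |
| dawn | 15.0 | 71.8 | 29.7 |
| dawn | 25.0 | 57.9 | 42.0 |
| dawn | 40.0 | 44.0 | 56.0 |
| dawn | 80.0 | 22.7 | 77.7 |

(scatter of a reading: 1 percentage point)

* part of the electrophile that has reacted at 3.0 min
* share of free nucleophile in free nucleophile and protonated nucleophile together, at 3.0 min

- acid set free is meant together with its idle adduct
- the analysis behind the earlier runs scatters by 1 percentage point, standard deviation
- steps thought possible: electrophile + nucleophile -> acid set free + target; nucleophile + acid set free <-> protonated nucleophile; acid set free + free base <-> salt of the base; free base <-> dormant form; nucleophile + acid set free <-> idle adduct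
- the earlier runs do not show how much of nucleophile is bound; that part of a forecast is a guess

We count turnovers. The count is the natural logarithm of charged over remaining electrophile, which in the asked flask is the limiting reagent. By its last reading the summer run has done 1.67, against a mean nucleophile of 51.9 mM, the charge less half of what has reacted, bound forms counted. That makes 0.358 /M/s for the count divided by mean nucleophile and time, our turnover constant. The dawn run gives 0.355 /M/s, about the same, so we leave the free base out of the count.

The asked flask is the summer run carried on to 3.0 min. Taking its mean nucleophile as the charge less half the electrophile charged, 50.0 mM, the count reaches 3.22, so we commit to 96.0% reacted. The readings do not show how much nucleophile is bound, so we give no number for its free share.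

The forecast gave 94.8% reacted (92% to 96.5%) and a free share of 93% (78% to 99%), calling the second “a guess with a wide range”. The flask gives 93.9% and 74.8%, a count of 2.80, lower than ours.

    electrophile + nucleophile → acid set free + target (k = 0.440 /M/s)
    nucleophile + acid set free ⇌ protonated nucleophile, settled at all times (K = 1300 /M)
    acid set free + free base ⇌ salt of the base (K = 3.50 × 10⁵ /M, k = 9.40 /M/s)
    free base ⇌ dormant form (K = 0.290, k = 0.0150 /s)
    nucleophile + acid set free ⇌ idle adduct, settled at all times (K = 50.0 /M)

Now the same reckoning on the neighbouring flask charged with 15 mM of nucleophile, less than its electrophile, so the limiting reagent has changed. With 0.5 of its electrophile supposed reacted, the same rule gives a mean nucleophile of 10.0 mM, the charge less a quarter of the electrophile charged. With the turnover constant 0.358 /M/s over 3.0 min, the count is 0.644, which leaves 52.5% of the electrophile. At 3.0 min the neighbouring flask holds 55.6% of its electrophile, a count of 0.587.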